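## Retrosynthetic overview

- No ring is made. Both carbocycles and the C5, C8, C9 and C10 stereocentres come intact from commercial (−)-sclareol (1); the arene is bought as a boronate.
- Diene: the vinyl carbinol of 1 is cut down to the methyl ketone (4), which gives the kinetic enol triflate (6) and, by vinylation, the 13(16),14-diene (7).
- Key disconnection, C19–O: the 19-ol (8) comes from 7 by hydroxylation of the axial 4β-methyl group, which also fixes the C4 stereocentre.
- Ester C–O and Z-alkene: 8 and (Z)-3-iodoacrylic acid (9) give the iodoacrylate (11); the aryl group is joined from boronate 12 with retention to give the target (13).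

Assumption: the hydroxylase used in step 4 is developed beforehand by directed evolution; this catalyst development is not counted as a step.

## Route

Step 1
Reactants: 1 (−)-sclareol, (5S,8R,9R,10S,13R)-labd-14-ene-8,13-diol
Product: 4 (5S,8R,9R,10S)-8-hydroxy-14,15-dinorlabdan-13-one, via labdane-8α,13,14,15-tetraol 2 (not isolated), via α-hydroxy aldehyde 3 (not isolated)
Conditions: OsO4 (2 mol %), NaIO4 (4 equiv), 2,6-lutidine (2 equiv), dioxane–H2O (3:1), 23 °C
Reagents that add atoms: none
Why: Lemieux–Johnson oxidation: catalytic OsO4 dihydroxylates only the monosubstituted vinyl group, NaIO4 cleaves the 14,15-diol and then the tertiary α-hydroxy aldehyde (as its hydrate) between C13 and C14, so the 13-oxygen ends up as the ketone oxygen and no ring stereocentre is touched.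

Step 2
Reactants: 4 (5S,8R,9R,10S)-8-hydroxy-14,15-dinorlabdan-13-one
Product: 6 (5S,8R,9R,10S)-8-hydroxy-14,15-dinorlabd-13(16)-en-13-yl trifluoromethanesulfonate, via dilithium alkoxide–enolate 5 (not isolated)
Conditions: LiN(iPr)2 (2.3 equiv), THF, −78 °C; then Comins' reagent (1.2 equiv), −78 → 0 °C; aq. NH4Cl
Reagents that add atoms: Comins' reagent, N-(5-chloropyridin-2-yl)-bis(trifluoromethanesulfonyl)imide, O=S(=O)(N(c1ccc(Cl)cn1)S(=O)(=O)C(F)(F)F)C(F)(F)F
Why: Kinetic enolate O-triflation: the first equivalent of base makes the hindered tertiary lithium alkoxide, the second removes a proton from the unhindered methyl group at −78 °C, and the triflimide traps the terminal enolate as the 1,1-disubstituted enol triflate.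

Step 3
Reactants: 6 (5S,8R,9R,10S)-8-hydroxy-14,15-dinorlabd-13(16)-en-13-yl trifluoromethanesulfonate
Product: 7 (5S,8R,9R,10S)-labda-13(16),14-dien-8-ol (iso-abienol)
Conditions: CH2=CHSnBu3 (1.3 equiv), Pd(PPh3)4 (5 mol %), LiCl (3 equiv), THF, 65 °C
Reagents that add atoms: tributyl(vinyl)stannane, C=C[Sn](CCCC)(CCCC)CCCC
Why: Stille coupling of an enol triflate: oxidative addition to zerovalent palladium, chloride-assisted transfer of the vinyl group and reductive elimination give the 2-substituted butadiene with the 13(16),14 pattern fixed by the triflate position; the free tertiary alcohol is tolerated.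

Step 4
Reactants: 7 (5S,8R,9R,10S)-labda-13(16),14-dien-8-ol
Product: 8 (4S,5R,8R,9R,10S)-labda-13(16),14-diene-8,19-diol
Conditions: evolved cytochrome P450 BM3 variant (cofactor heme b, C34H32FeN4O4; 0.1 mol %), NADP+ (cat.), glucose dehydrogenase, D-glucose (3 equiv), air, K2HPO4/KH2PO4 buffer pH 8.0, 2% hydroxypropyl-β-cyclodextrin, 25 °C
Reagents that add atoms: dioxygen, O=O
Why: Proposed new method: site-selective hydroxylation of the axial 4β-methyl group (C19) of a 4,4-dimethyl labdane by a laboratory-evolved P450 BM3 variant. The oxoiron porphyrin radical cation (tetravalent iron) abstracts a hydrogen atom from the C–H bond held closest to the oxo ligand, and the carbon radical rebounds onto the iron-bound hydroxyl, so the C19–O bond forms without touching the ring. Because the two geminal methyl groups are diastereotopic, choosing C19 over C18 sets the (4S) quaternary centre. Methyl C–H bonds are about 3 kcal/mol stronger than the ring CH2 bonds, so the selectivity must be positional. Known variants bind this decalin with ring A over the heme and hydroxylate C3, two bonds from C19. Residues lining ring A (positions 75, 78, 82, 87, 263, 328, 437) are therefore re-shaped by iterative saturation mutagenesis to push the C2–C3 edge away and lower the β-face methyl onto the oxo ligand, while the diene chain stays in the access channel far from iron. Screening is by LC-MS for the 19-ol against the 18-ol, 3-ol and epoxides. Closest known reaction type: P450 rebound hydroxylation, as in BM3-variant C3 hydroxylation of sclareol and sclareolide, C19 oxidation of ent-kaurene by kaurene oxidase, and fungal ring A hydroxylation of sclareol.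

Step 5
Reactants: 8 (4S,5R,8R,9R,10S)-labda-13(16),14-diene-8,19-diol; 9 (Z)-3-iodoacrylic acid
Product: 11 (4S,5R,8R,9R,10S)-8-hydroxylabda-13(16),14-dien-19-yl (Z)-3-iodoacrylate, via O-acylisourea 10 (not isolated)
Conditions: DCC (1.2 equiv), DMAP (5 mol %), CH2Cl2, −20 → 0 °C, dark
Reagents that add atoms: none
Why: Steglich esterification: only the primary 19-OH is acylated because the 8α-OH is tertiary and hindered, and the low temperature and small DMAP loading keep the Z-iodoalkene from isomerising.

Step 6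
Reactants: 11 (4S,5R,8R,9R,10S)-8-hydroxylabda-13(16),14-dien-19-yl (Z)-3-iodoacrylate; 12 2-methoxy-4-(4,4,5,5-tetramethyl-1,3,2-dioxaborolan-2-yl)phenol
Product: 13 (4S,5R,8R,9R,10S)-8-hydroxylabda-13(16),14-dien-19-yl (Z)-ferulate (target)
Conditions: PdCl2(dppf) (3 mol %), K3PO4 (2 equiv), THF–H2O (10:1), 23–40 °C, dark
Reagents that add atoms: none
Why: Suzuki–Miyaura coupling: oxidative addition of the Z-vinyl iodide to zerovalent palladium and reductive elimination both proceed with retention, so the Z-ferulate forms under mild conditions without protecting the phenol, and the neopentyl-type ester, the diene and the tertiary alcohol are inert.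

## Compound list

1 | (−)-sclareol, (5S,8R,9R,10S,13R)-labd-14-ene-8,13-diol | C=C[C@](C)(O)CC[C@@H]1[C@@]2(C)CCCC(C)(C)[C@@H]2CC[C@@]1(C)O | starting material
2 | (13R,14RS)-labdane-8α,13,14,15-tetraol | OCC(O)[C@](C)(O)CC[C@@H]1[C@@]2(C)CCCC(C)(C)[C@@H]2CC[C@@]1(C)O | intermediate
3 | (13R)-8α,13-dihydroxy-15-norlabdan-14-al | O=C[C@](C)(O)CC[C@@H]1[C@@]2(C)CCCC(C)(C)[C@@H]2CC[C@@]1(C)O | intermediate
4 | (5S,8R,9R,10S)-8-hydroxy-14,15-dinorlabdan-13-one | CC(=O)CC[C@@H]1[C@@]2(C)CCCC(C)(C)[C@@H]2CC[C@@]1(C)O | intermediate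
5 | dilithium 8-alkoxide 13(16)-enolate of 4 | [Li+].[Li+].C=C([O-])CC[C@@H]1[C@@]2(C)CCCC(C)(C)[C@@H]2CC[C@@]1(C)[O-] | intermediate
6 | (5S,8R,9R,10S)-8-hydroxy-14,15-dinorlabd-13(16)-en-13-yl trifluoromethanesulfonate | C=C(OS(=O)(=O)C(F)(F)F)CC[C@@H]1[C@@]2(C)CCCC(C)(C)[C@@H]2CC[C@@]1(C)O | intermediate
7 | (5S,8R,9R,10S)-labda-13(16),14-dien-8-ol (iso-abienol) | C=CC(=C)CC[C@@H]1[C@@]2(C)CCCC(C)(C)[C@@H]2CC[C@@]1(C)O | intermediate
8 | (4S,5R,8R,9R,10S)-labda-13(16),14-diene-8,19-diol | C=CC(=C)CC[C@@H]1[C@@]2(C)CCC[C@](C)(CO)[C@@H]2CC[C@@]1(C)O | intermediate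
9 | (Z)-3-iodoacrylic acid | OC(=O)/C=C\I | starting material
10 | O-[(Z)-3-iodoacryloyl]-N,N′-dicyclohexylisourea | I/C=C\C(=O)OC(=NC1CCCCC1)NC1CCCCC1 | intermediate
11 | (4S,5R,8R,9R,10S)-8-hydroxylabda-13(16),14-dien-19-yl (Z)-3-iodoacrylate | C=CC(=C)CC[C@@H]1[C@@]2(C)CCC[C@](C)(COC(=O)/C=C\I)[C@@H]2CC[C@@]1(C)O | intermediate
12 | 2-methoxy-4-(4,4,5,5-tetramethyl-1,3,2-dioxaborolan-2-yl)phenol | COc1cc(B2OC(C)(C)C(C)(C)O2)ccc1O | starting material
13 | (4S,5R,8R,9R,10S)-8-hydroxylabda-13(16),14-dien-19-yl (Z)-3-(4-hydroxy-3-methoxyphenyl)prop-2-enoate | C=CC(=C)CC[C@@H]1[C@@]2(C)CCC[C@](C)(COC(=O)/C=C\c3ccc(O)c(OC)c3)[C@@H]2CC[C@@]1(C)O | target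

## Step count and risks

Total steps: 6. Longest linear sequence: 6 steps (1 → 4 → 6 → 7 → 8 → 11 → 13).

**Step 4 (the proposed new step).** No existing catalyst is known to deliver the 19-ol selectively; the evolved enzyme may instead give the 18-ol, ring CH2 alcohols or diene epoxides. The fallback uses known chemistry, sets out from 1 and comes back at 8. Preparative fermentation of sclareol with a Cunninghamella strain, a fungal ring A hydroxylation that I recall as reported but have not checked, gives 19-hydroxysclareol F1 among the 2α-, 3β- and 18-hydroxy isomers, which are separated by chromatography. Peracetylation (AcCl, PhNMe2) gives the 8,13,19-triacetate F2. Elimination of the tertiary allylic acetate with Pd(PPh3)4 (dioxane, 100 °C) gives 8α,19-diacetoxylabda-13(16),14-diene F3, which is separated from the 12,14-diene isomers on AgNO3–silica. LiAlH4 then removes both acetates and gives 8.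

**Step 2.** Enolisation may occur partly toward C12, the δ-hydroxy ketone may sit as its hemiketal, and the alkoxide may be triflated. The fallback sets out from 1 and comes back at 7, replacing steps 1–3 by an allylic elimination. Sclareol is acetylated (AcCl, PhNMe2) to sclareol 8,13-diacetate F4. Elimination with Pd(PPh3)4 (dioxane, 100 °C) gives 8α-acetoxylabda-13(16),14-diene F5 after removal of the 12,14-dienes on AgNO3–silica. LiAlH4 cleaves the tertiary acetate and gives 7.

**Step 6.** The Z-alkene may isomerise to E under palladium and base, or the diene may undergo Heck side reactions. The fallback sets out from 8 and comes back at 13, making the Z-alkene by olefination instead of cross-coupling. Compound 8 is acylated at O19 with bromoacetyl bromide and pyridine to give the 19-bromoacetate F6. Diphenyl phosphite and Et3N convert it (Michaelis–Becker) into the 19-(diphenoxyphosphoryl)acetate F7. An Ando-type Z-selective Horner–Wadsworth–Emmons reaction with 4-(tert-butyldimethylsilyloxy)-3-methoxybenzaldehyde (NaI, DBU, THF, 0 °C) gives the silyl-protected Z-ferulate F8. Bu4NF buffered with AcOH frees the phenol and gives 13.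

## Further compounds

F1 | step 4 | 19-hydroxysclareol, (4S,5R,8R,9R,10S,13R)-labd-14-ene-8,13,19-triol | C=C[C@](C)(O)CC[C@@H]1[C@@]2(C)CCC[C@](C)(CO)[C@@H]2CC[C@@]1(C)O
F2 | step 4 | (4S,5R,8R,9R,10S,13R)-labd-14-ene-8,13,19-triyl triacetate | C=C[C@](C)(OC(C)=O)CC[C@@H]1[C@@]2(C)CCC[C@](C)(COC(C)=O)[C@@H]2CC[C@@]1(C)OC(C)=O
F3 | step 4 | (4S,5R,8R,9R,10S)-labda-13(16),14-diene-8,19-diyl diacetate | C=CC(=C)CC[C@@H]1[C@@]2(C)CCC[C@](C)(COC(C)=O)[C@@H]2CC[C@@]1(C)OC(C)=O
F4 | step 2 | sclareol diacetate, (5S,8R,9R,10S,13R)-labd-14-ene-8,13-diyl diacetate | C=C[C@](C)(OC(C)=O)CC[C@@H]1[C@@]2(C)CCCC(C)(C)[C@@H]2CC[C@@]1(C)OC(C)=O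
F5 | step 2 | (5S,8R,9R,10S)-labda-13(16),14-dien-8-yl acetate | C=CC(=C)CC[C@@H]1[C@@]2(C)CCCC(C)(C)[C@@H]2CC[C@@]1(C)OC(C)=O
F6 | step 6 | (4S,5R,8R,9R,10S)-8-hydroxylabda-13(16),14-dien-19-yl bromoacetate | C=CC(=C)CC[C@@H]1[C@@]2(C)CCC[C@](C)(COC(=O)CBr)[C@@H]2CC[C@@]1(C)O
F7 | step 6 | (4S,5R,8R,9R,10S)-8-hydroxylabda-13(16),14-dien-19-yl (diphenoxyphosphoryl)acetate | C=CC(=C)CC[C@@H]1[C@@]2(C)CCC[C@](C)(COC(=O)CP(=O)(Oc3ccccc3)Oc3ccccc3)[C@@H]2CC[C@@]1(C)O
F8 | step 6 | (4S,5R,8R,9R,10S)-8-hydroxylabda-13(16),14-dien-19-yl (Z)-3-[4-(tert-butyldimethylsilyloxy)-3-methoxyphenyl]prop-2-enoate | C=CC(=C)CC[C@@H]1[C@@]2(C)CCC[C@](C)(COC(=O)/C=C\c3ccc(O[Si](C)(C)C(C)(C)C)c(OC)c3)[C@@H]2CC[C@@]1(C)O
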